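**Strategy.** Everything rests on disconnecting the side chain between the tertiary carbinol carbon C13 and the acetoxy-bearing carbon C14. The key step adds a chiral (Z)-γ-alkoxyallylborane to aldehyde 13, in which rings A and B and all four ring stereocentres are already in place: one Zimmerman–Traxler event forms C13–C14 and fixes C14 by reagent control, the vinyl group being a latent C15 hydroxymethyl. The step exploits the contiguous oxygenation C13–C14–C15 on the chain attached to C9 of ring B: after oxidation at C13, the C14 ether steers methyl addition to C13 by chelation. The core comes from asymmetric conjugate addition/allylation (C8, C9) and a Diels–Alder closure of ring A (C4, C5).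

Key step: step 9

Remarks on the chemistry (assumptions):
- Atom labels follow halimane numbering: ring A = C1–C5 and C10; ring B = C5–C10; C17 and C20 are the methyl groups on C8 and C9; C18 is the carboxyl carbon and C19 the methyl group on C4; the side chain C11–C15 starts at C9; C16 is the methyl group on C13. PMB = 4-methoxybenzyl, Ipc = isopinocampheyl.
- In step 1 the enantiomer of the phosphoramidite ligand is the one that delivers methyl to give the 3R enolate (C8 R); all later stereocentres are set relative to it or by reagent control.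

Step 1
Reactants: 1 2-methylcyclohex-2-en-1-one
Product: 3 (R)-2,3-dimethyl-1-[(trimethylsilyl)oxy]cyclohex-1-ene, via aluminium enolate 2 (not isolated)
Conditions: Me3Al, CuTC (2 mol %), chiral phosphoramidite L* (4 mol %), Et2O, −30 °C; then TMSOTf, −30 → 0 °C
Reagents that add atoms: trimethylaluminium C[Al](C)C; trimethylsilyl triflate C[Si](C)(C)OS(=O)(=O)C(F)(F)F
Why: Copper-catalysed asymmetric conjugate addition of methyl (ligand control sets C8, R) gives the tetrasubstituted aluminium enolate regiospecifically, and O-silylation stores it as the silyl enol ether.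

Step 2
Reactants: 3 (R)-2,3-dimethyl-1-[(trimethylsilyl)oxy]cyclohex-1-ene
Product: 5 (2S,3R)-2-allyl-2,3-dimethylcyclohexan-1-one, via lithium enolate 4 (not isolated)
Conditions: MeLi, THF, 0 °C → rt; then HMPA, allyl bromide, −78 → 0 °C
Reagents that add atoms: allyl bromide C=CCBr
Why: Si–O cleavage by MeLi regenerates the tetrasubstituted lithium enolate, and enolate C-alkylation with the reactive allylic halide should occur anti to the neighbouring C8 methyl group, which sets the quaternary C9 (S) with the two methyl groups cis.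

Step 3
Reactants: 5 (2S,3R)-2-allyl-2,3-dimethylcyclohexan-1-one
Product: 7 (5R,6S)-6-allyl-5,6-dimethylcyclohex-1-en-1-yl trifluoromethanesulfonate, via potassium enolate 6 (not isolated)
Conditions: KHMDS, THF, −78 °C; then PhNTf2, −78 → 0 °C
Reagents that add atoms: N-phenylbis(trifluoromethanesulfonimide) O=S(=O)(N(c1ccccc1)S(=O)(=O)C(F)(F)F)C(F)(F)F
Why: Only C5 carries α-hydrogens (C9 is quaternary), so deprotonation and enolate O-triflation can give only one enol triflate.

Step 4
Reactants: 7 (5R,6S)-6-allyl-5,6-dimethylcyclohex-1-en-1-yl trifluoromethanesulfonate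
Product: 9 3-[(1S,6R)-1,6-dimethyl-2-{[(trifluoromethyl)sulfonyl]oxy}cyclohex-2-en-1-yl]propan-1-ol, via B-alkyl-9-BBN adduct 8 (not isolated)
Conditions: 9-BBN, THF, 0 °C → rt; then NaBO3·4H2O, THF/H2O, rt
Reagents that add atoms: sodium perborate [Na+].[Na+].O[B-]1(O)OO[B-](O)(O)OO1
Why: Anti-Markovnikov hydroboration–oxidation with bulky 9-BBN should select the monosubstituted alkene over the electron-poor trisubstituted enol triflate, and the mild perborate oxidation should spare the triflate.

Step 5
Reactants: 9 3-[(1S,6R)-1,6-dimethyl-2-{[(trifluoromethyl)sulfonyl]oxy}cyclohex-2-en-1-yl]propan-1-ol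
Product: 10 3-[(1S,6R)-2-ethenyl-1,6-dimethylcyclohex-2-en-1-yl]propan-1-ol
Conditions: tributyl(vinyl)stannane, Pd(PPh3)4 (5 mol %), LiCl, THF, 65 °C
Reagents that add atoms: tributyl(vinyl)stannane C=C[Sn](CCCC)(CCCC)CCCC
Why: Stille coupling of the enol triflate installs C1–C2 and tolerates the free alcohol; the allyl group was converted beforehand so that no 1,5-diene able to undergo a Cope rearrangement enters the thermal step 6.

Step 6
Reactants: 10 3-[(1S,6R)-2-ethenyl-1,6-dimethylcyclohex-2-en-1-yl]propan-1-ol; 11 methyl methacrylate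
Product: 12 methyl (1S,5S,6R,8aS)-5-(3-hydroxypropyl)-1,5,6-trimethyl-1,2,3,5,6,7,8,8a-octahydronaphthalene-1-carboxylate (halimane C4 S, C5 S, C8 R, C9 S; C1=C10 double bond)
Conditions: neat 11 (excess), BHT (cat.), sealed tube, 150 °C
Reagents that add atoms: none
Why: Diels–Alder reaction of the 1-vinylcyclohexene-type diene closes ring A with "ortho" regiochemistry (the ester-bearing carbon bonds to C5) and leaves the C1=C10 alkene; the dienophile should add anti to the pseudoaxial C9 chain (the larger C9 substituent avoids A(1,2) strain with the vinyl group), which sets C5 (S), and the exo orientation of the ester with the methyl group endo, which uncatalysed α-methyl acrylates do not disfavour, sets C4 (S), the minor C4 and C5 isomers being removed by chromatography.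

Step 7
Reactants: 12 methyl (1S,5S,6R,8aS)-5-(3-hydroxypropyl)-1,5,6-trimethyl-1,2,3,5,6,7,8,8a-octahydronaphthalene-1-carboxylate
Product: 13 methyl (1S,5S,6R,8aS)-1,5,6-trimethyl-5-(3-oxopropyl)-1,2,3,5,6,7,8,8a-octahydronaphthalene-1-carboxylate (C13 aldehyde)
Conditions: Dess–Martin periodinane, NaHCO3, CH2Cl2, 0 °C → rt
Reagents that add atoms: none
Why: Dess–Martin oxidation converts the primary alcohol to the aldehyde without touching the ester or the ring alkene.

Step 8
Reactants: 14 4-methoxybenzyl alcohol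
Product: 15 allyl 4-methoxybenzyl ether
Conditions: NaH, allyl bromide, THF/DMF, 0 °C → rt
Reagents that add atoms: allyl bromide C=CCBr
Why: Williamson ether synthesis of the alkoxide with a reactive allylic halide.

Step 9
Reactants: 13 C13 aldehyde; 15 allyl 4-methoxybenzyl ether; 16 (−)-B-methoxydiisopinocampheylborane (from (+)-α-pinene)
Product: 19 methyl (1S,5S,6R,8aS)-5-{(3R,4R)-3-hydroxy-4-[(4-methoxybenzyl)oxy]hex-5-en-1-yl}-1,5,6-trimethyl-1,2,3,5,6,7,8,8a-octahydronaphthalene-1-carboxylate (13R,14R), via lithiated allyl ether 17 (not isolated), via allylborane 18 (not isolated)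
Conditions: 15, s-BuLi, THF, −78 °C; 16, −78 °C; BF3·OEt2; then 13, −78 °C; then NaOH, H2O2, 0 °C → rt
Reagents that add atoms: none
Why: Metalation of 15 gives the (Z)-γ-alkoxyallyl anion 17, which is trapped by 16 and released by BF3 as the (Z)-γ-alkoxyallylborane 18; this adds to aldehyde 13 through a closed six-membered Zimmerman–Traxler transition state with allylic transposition. The closest known reaction type is the Brown alkoxyallylboration of aliphatic aldehydes with (Z)-γ-alkoxyallyl-Ipc2B reagents; no ring is closed. The (Z)-geometry of 18 translates into the syn relation of O13 and O14, and the Ipc groups derived from (+)-α-pinene direct attack to the Si face of the aldehyde, so that C13 should be R and C14 R under reagent control, the remote ring stereocentres having no say. C14 is the lasting stereocentre, while C13 is set only temporarily and is erased in step 10. The step needs bond formation at the oxygen-bearing γ-carbon, which the chair transition state enforces, and retention of the (Z)-borane geometry, which holding −78 °C secures against 1,3-boratropic shift. It also needs allylic rather than benzylic metalation of 15, which the kinetic acidity of the allylic α-oxy position towards s-BuLi at −78 °C should secure.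

Step 10
Reactants: 19 (13R,14R)-homoallylic alcohol
Product: 20 methyl (1S,5S,6R,8aS)-5-{(4R)-4-[(4-methoxybenzyl)oxy]-3-oxohex-5-en-1-yl}-1,5,6-trimethyl-1,2,3,5,6,7,8,8a-octahydronaphthalene-1-carboxylate (C13 ketone)
Conditions: Dess–Martin periodinane, NaHCO3, CH2Cl2, 0 °C; used at once
Reagents that add atoms: none
Why: Dess–Martin oxidation under buffered, non-basic conditions should give the α-alkoxy β,γ-unsaturated ketone without epimerising C14 or moving the vinyl double bond into conjugation.

Step 11
Reactants: 20 C13 ketone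
Product: 21 methyl (1S,5S,6R,8aS)-5-{(3S,4R)-3-hydroxy-4-[(4-methoxybenzyl)oxy]-3-methylhex-5-en-1-yl}-1,5,6-trimethyl-1,2,3,5,6,7,8,8a-octahydronaphthalene-1-carboxylate (13S,14R)
Conditions: MeMgBr, Et2O/CH2Cl2, −78 °C
Reagents that add atoms: methylmagnesium bromide C[Mg]Br
Why: Cram-chelate addition: magnesium bridges the C13 carbonyl and the C14 ether oxygen and methyl adds to the chelate face opposite the vinyl group, which sets C13 (S), while the hindered C18 ester on the quaternary C4 should not react at −78 °C.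

Step 12
Reactants: 21 (13S,14R)-tertiary alcohol PMB ether
Product: 22 methyl (1S,5S,6R,8aS)-5-[(3S,4R)-3,4-dihydroxy-3-methylhex-5-en-1-yl]-1,5,6-trimethyl-1,2,3,5,6,7,8,8a-octahydronaphthalene-1-carboxylate
Conditions: DDQ, CH2Cl2/pH 7 buffer, 0 °C; dilute AcOH work-up
Reagents that add atoms: none
Why: Oxidative PMB ether cleavage leaves alkenes and ester alone, and any p-methoxybenzylidene acetal formed with the neighbouring tertiary alcohol is hydrolysed in the acidic work-up.

Step 13
Reactants: 22 diol methyl ester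
Product: 23 (1S,5S,6R,8aS)-5-[(3S,4R)-3,4-dihydroxy-3-methylhex-5-en-1-yl]-1,5,6-trimethyl-1,2,3,5,6,7,8,8a-octahydronaphthalene-1-carboxylic acid
Conditions: NaSEt, DMF, 90 °C; then dilute HCl
Reagents that add atoms: none
Why: SN2 dealkylation of the methyl ester by thiolate at the O–CH3 carbon frees the carboxylic acid on the quaternary C4, which resists saponification, before any base-labile acetate is present.

Step 14
Reactants: 23 diol acid
Product: 24 (1S,5S,6R,8aS)-5-[(3S,4R)-4-acetoxy-3-hydroxy-3-methylhex-5-en-1-yl]-1,5,6-trimethyl-1,2,3,5,6,7,8,8a-octahydronaphthalene-1-carboxylic acid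
Conditions: Ac2O, pyridine, DMAP (cat.), CH2Cl2, 0 °C; aqueous work-up
Reagents that add atoms: acetic anhydride CC(=O)OC(C)=O
Why: Acylation should take the secondary allylic C14 alcohol only, since the tertiary C13 alcohol is too hindered and any mixed anhydride of the hindered acid is hydrolysed on work-up.

Step 15
Reactants: 24 14-acetate with vinyl group
Product: 26 (1S,5S,6R,8aS)-5-[(3S,4S)-4-acetoxy-3-hydroxy-3-methyl-5-oxopentyl]-1,5,6-trimethyl-1,2,3,5,6,7,8,8a-octahydronaphthalene-1-carboxylic acid (C15 aldehyde), via terminal diol 25 (not isolated)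
Conditions: OsO4 (2 mol %), NaIO4, THF/H2O, 0 °C → rt; crude product taken on directly
Reagents that add atoms: osmium tetroxide O=[Os](=O)(=O)=O (catalytic oxygen carrier); sodium periodate [Na+].[O-]I(=O)(=O)=O (terminal oxidant)
Why: Lemieux–Johnson oxidation: osmylation should select the monosubstituted side-chain alkene over the hindered trisubstituted C1=C10 alkene next to the quaternary C9, and periodate cleaves the terminal diol, the C13/C14 pair being safe because O14 is acylated.

Step 16
Reactants: 26 C15 aldehyde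
Product: 27 target, (1S,5S,6R,8aS)-5-[(3S,4R)-4-acetoxy-3,5-dihydroxy-3-methylpentyl]-1,5,6-trimethyl-1,2,3,5,6,7,8,8a-octahydronaphthalene-1-carboxylic acid
Conditions: Me4NBH(OAc)3, AcOH/MeCN, −20 °C
Reagents that add atoms: none
Why: Hydroxyl-directed triacetoxyborohydride reduction of the β-hydroxy aldehyde (Evans–Saksena conditions) works in acidic medium, which should avoid the base-induced O14→O15 acetyl migration and retro-aldol cleavage.

**Compound list**

1 | 2-methylcyclohex-2-en-1-one | CC1=CCCCC1=O | starting material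
2 | dimethylaluminium (R)-2,3-dimethylcyclohex-1-en-1-olate | CC1=C(O[Al](C)C)CCC[C@H]1C | intermediate
3 | (R)-2,3-dimethyl-1-[(trimethylsilyl)oxy]cyclohex-1-ene | CC1=C(O[Si](C)(C)C)CCC[C@H]1C | intermediate
4 | lithium (R)-2,3-dimethylcyclohex-1-en-1-olate | CC1=C(O[Li])CCC[C@H]1C | intermediate
5 | (2S,3R)-2-allyl-2,3-dimethylcyclohexan-1-one | C=CC[C@]1(C)C(=O)CCC[C@H]1C | intermediate
6 | potassium (5R,6S)-6-allyl-5,6-dimethylcyclohex-1-en-1-olate | C=CC[C@]1(C)C(O[K])=CCC[C@H]1C | intermediate
7 | (5R,6S)-6-allyl-5,6-dimethylcyclohex-1-en-1-yl trifluoromethanesulfonate | C=CC[C@]1(C)C(OS(=O)(=O)C(F)(F)F)=CCC[C@H]1C | intermediate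
8 | B-alkyl-9-BBN adduct of 7 (boron on the terminal chain carbon) | C1CCC2CCCC1B2CCC[C@]1(C)C(OS(=O)(=O)C(F)(F)F)=CCC[C@H]1C | intermediate
9 | 3-[(1S,6R)-1,6-dimethyl-2-{[(trifluoromethyl)sulfonyl]oxy}cyclohex-2-en-1-yl]propan-1-ol | OCCC[C@]1(C)C(OS(=O)(=O)C(F)(F)F)=CCC[C@H]1C | intermediate
10 | 3-[(1S,6R)-2-ethenyl-1,6-dimethylcyclohex-2-en-1-yl]propan-1-ol | OCCC[C@]1(C)C(C=C)=CCC[C@H]1C | intermediate
11 | methyl methacrylate | C=C(C)C(=O)OC | starting material
12 | methyl (1S,5S,6R,8aS)-5-(3-hydroxypropyl)-1,5,6-trimethyl-1,2,3,5,6,7,8,8a-octahydronaphthalene-1-carboxylate | OCCC[C@]1(C)C2=CCC[C@](C)(C(=O)OC)[C@H]2CC[C@H]1C | intermediate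
13 | methyl (1S,5S,6R,8aS)-1,5,6-trimethyl-5-(3-oxopropyl)-1,2,3,5,6,7,8,8a-octahydronaphthalene-1-carboxylate | O=CCC[C@]1(C)C2=CCC[C@](C)(C(=O)OC)[C@H]2CC[C@H]1C | intermediate
14 | 4-methoxybenzyl alcohol | COc1ccc(CO)cc1 | starting material
15 | allyl 4-methoxybenzyl ether | C=CCOCc1ccc(OC)cc1 | intermediate
16 | (−)-B-methoxydiisopinocampheylborane | COB([C@@H]1C[C@@H]2C[C@H]([C@H]1C)C2(C)C)[C@@H]1C[C@@H]2C[C@H]([C@H]1C)C2(C)C | starting material
17 | (Z)-3-[(4-methoxybenzyl)oxy]allyllithium | [Li]C/C=C\OCc1ccc(OC)cc1 | intermediate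
18 | (Z)-{3-[(4-methoxybenzyl)oxy]allyl}diisopinocampheylborane | COc1ccc(CO/C=C\CB([C@@H]2C[C@@H]3C[C@H]([C@H]2C)C3(C)C)[C@@H]2C[C@@H]3C[C@H]([C@H]2C)C3(C)C)cc1 | intermediate
19 | (13R,14R)-homoallylic alcohol: methyl ester core with side chain (3R,4R)-3-hydroxy-4-[(4-methoxybenzyl)oxy]hex-5-en-1-yl on C9 | C=C[C@@H](OCc1ccc(OC)cc1)[C@H](O)CC[C@]1(C)C2=CCC[C@](C)(C(=O)OC)[C@H]2CC[C@H]1C | intermediate
20 | C13 ketone: side chain (4R)-4-[(4-methoxybenzyl)oxy]-3-oxohex-5-en-1-yl | C=C[C@@H](OCc1ccc(OC)cc1)C(=O)CC[C@]1(C)C2=CCC[C@](C)(C(=O)OC)[C@H]2CC[C@H]1C | intermediate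
21 | (13S,14R)-tertiary alcohol: side chain (3S,4R)-3-hydroxy-4-[(4-methoxybenzyl)oxy]-3-methylhex-5-en-1-yl | C=C[C@@H](OCc1ccc(OC)cc1)[C@@](C)(O)CC[C@]1(C)C2=CCC[C@](C)(C(=O)OC)[C@H]2CC[C@H]1C | intermediate
22 | diol methyl ester: side chain (3S,4R)-3,4-dihydroxy-3-methylhex-5-en-1-yl | C=C[C@@H](O)[C@@](C)(O)CC[C@]1(C)C2=CCC[C@](C)(C(=O)OC)[C@H]2CC[C@H]1C | intermediate
23 | diol acid: as 22 with free C18 carboxylic acid | C=C[C@@H](O)[C@@](C)(O)CC[C@]1(C)C2=CCC[C@](C)(C(=O)O)[C@H]2CC[C@H]1C | intermediate
24 | 14-acetate acid: side chain (3S,4R)-4-acetoxy-3-hydroxy-3-methylhex-5-en-1-yl | C=C[C@@H](OC(C)=O)[C@@](C)(O)CC[C@]1(C)C2=CCC[C@](C)(C(=O)O)[C@H]2CC[C@H]1C | intermediate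
25 | terminal diol from 24 (both epimers at the new carbinol carbon) | OCC(O)[C@@H](OC(C)=O)[C@@](C)(O)CC[C@]1(C)C2=CCC[C@](C)(C(=O)O)[C@H]2CC[C@H]1C | intermediate
26 | C15 aldehyde: side chain (3S,4S)-4-acetoxy-3-hydroxy-3-methyl-5-oxopentyl | O=C[C@@H](OC(C)=O)[C@@](C)(O)CC[C@]1(C)C2=CCC[C@](C)(C(=O)O)[C@H]2CC[C@H]1C | intermediate
27 | (1S,5S,6R,8aS)-5-[(3S,4R)-4-acetoxy-3,5-dihydroxy-3-methylpentyl]-1,5,6-trimethyl-1,2,3,5,6,7,8,8a-octahydronaphthalene-1-carboxylic acid (CNP0164901.1) | CC(=O)O[C@H](CO)[C@@](C)(O)CC[C@]1(C)C2=CCC[C@](C)(C(=O)O)[C@H]2CC[C@H]1C | target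

**Step count.** Total: 16 steps. Longest linear sequence: 15 steps (steps 1–7 and 9–16; step 8 prepares the side fragment).

**The three steps most likely to fail**

1. Step 6 (Diels–Alder). What may go wrong: the two C9 substituents differ little in size, so π-facial discrimination may be poor; the ester may not prefer the exo position, so up to four diastereomers can form; the dienophile may polymerise before the hindered diene is consumed.
Fallback (sets out from 10, comes back at 12): a Lewis-acid-catalysed, exo-selective cycloaddition with an enal at low temperature.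
 - Alcohol 10 is silylated (TBSCl, imidazole, DMF) to give the silyl ether of 10, F1.
 - F1 and methacrolein are combined in CH2Cl2 at −40 °C with catalytic B(C6F5)3. This bulky Lewis acid is known to make cycloadditions of α-substituted enals with 1-substituted dienes exo-selective, and at this temperature small conformational preferences of the diene count for more. This should give the C18 aldehyde F2 with the formyl group cis to H5.
 - Pinnick oxidation (NaClO2, NaH2PO4, 2-methyl-2-butene) gives the C18 acid F3.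
 - TMSCHN2 in toluene/MeOH gives the methyl ester silyl ether F4.
 - TBAF in THF returns to 12.

2. Step 11 (methyl addition to ketone 20). What may go wrong: the C14 hydrogen is both α to the ketone and allylic, so the Grignard reagent may enolise the ketone, which would epimerise C14 or move the double bond into conjugation; chelation control may also be incomplete.
Fallback (sets out from 19, ends at 27): the vinyl group is taken out before the ketone is made, so that the chelation-controlled addition is run on a non-allylic α,β-dialkoxy ketone.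
 - OsO4/NaIO4 then NaBH4 converts 19 into the C13,C15-diol F5.
 - TBDPSCl/imidazole protects the primary alcohol to give the silyl ether F6.
 - Dess–Martin oxidation gives the ketone F7.
 - MeMgBr (Et2O/CH2Cl2, −78 °C, Cram chelate through the C14 PMB ether) gives the tertiary alcohol F8.
 - DDQ gives the diol F9.
 - NaSEt in DMF gives the acid F10.
 - Ac2O/pyridine gives the 14-acetate F11.
 - HF·pyridine in THF removes the silyl group under acidic conditions and gives 27.

3. Step 15 (oxidative cleavage beside the acetate). What may go wrong: the acetyl group may migrate from O14 to the new neighbouring hydroxyl in diol 25, which would expose the C13/C14 diol to periodate cleavage; the β-hydroxy aldehyde 26 may undergo retro-aldol loss before it is reduced.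
Fallback (sets out from 21, ends at 27): the cleavage is run while O14 still carries the PMB ether.
 - OsO4/NaIO4 then NaBH4 converts 21 into the primary alcohol F12.
 - TBDPSCl/imidazole converts F12 into the tertiary alcohol F8.
 - The sequence described above then follows through the diol F9, the acid F10 and the 14-acetate F11 to 27.

Further compounds
F1 | step 6 | tert-butyldimethylsilyl ether of 10 | CC(C)(C)[Si](C)(C)OCCC[C@]1(C)C(C=C)=CCC[C@H]1C
F2 | step 6 | C18 aldehyde cycloadduct (silyl ether; CHO on C4 cis to H5) | CC(C)(C)[Si](C)(C)OCCC[C@]1(C)C2=CCC[C@](C)(C=O)[C@H]2CC[C@H]1C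
F3 | step 6 | C18 carboxylic acid (silyl ether) | CC(C)(C)[Si](C)(C)OCCC[C@]1(C)C2=CCC[C@](C)(C(=O)O)[C@H]2CC[C@H]1C
F4 | step 6 | tert-butyldimethylsilyl ether of 12 | CC(C)(C)[Si](C)(C)OCCC[C@]1(C)C2=CCC[C@](C)(C(=O)OC)[C@H]2CC[C@H]1C
F5 | step 11 | (13R,14R)-13,15-diol 14-PMB ether methyl ester | OC[C@@H](OCc1ccc(OC)cc1)[C@H](O)CC[C@]1(C)C2=CCC[C@](C)(C(=O)OC)[C@H]2CC[C@H]1C
F6 | step 11 | 15-O-TBDPS ether of F5 | CC(C)(C)[Si](OC[C@@H](OCc1ccc(OC)cc1)[C@H](O)CC[C@]1(C)C2=CCC[C@](C)(C(=O)OC)[C@H]2CC[C@H]1C)(c1ccccc1)c1ccccc1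
F7 | step 11 | C13 ketone with 14-OPMB and 15-OTBDPS | CC(C)(C)[Si](OC[C@@H](OCc1ccc(OC)cc1)C(=O)CC[C@]1(C)C2=CCC[C@](C)(C(=O)OC)[C@H]2CC[C@H]1C)(c1ccccc1)c1ccccc1
F8 | step 11 | (13S,14R)-tertiary alcohol with 14-OPMB and 15-OTBDPS, methyl ester | CC(C)(C)[Si](OC[C@@H](OCc1ccc(OC)cc1)[C@@](C)(O)CC[C@]1(C)C2=CCC[C@](C)(C(=O)OC)[C@H]2CC[C@H]1C)(c1ccccc1)c1ccccc1
F9 | step 11 | (13S,14R)-13,14-diol 15-OTBDPS methyl ester | CC(C)(C)[Si](OC[C@@H](O)[C@@](C)(O)CC[C@]1(C)C2=CCC[C@](C)(C(=O)OC)[C@H]2CC[C@H]1C)(c1ccccc1)c1ccccc1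
F10 | step 11 | (13S,14R)-13,14-diol 15-OTBDPS C18 acid | CC(C)(C)[Si](OC[C@@H](O)[C@@](C)(O)CC[C@]1(C)C2=CCC[C@](C)(C(=O)O)[C@H]2CC[C@H]1C)(c1ccccc1)c1ccccc1
F11 | step 11 | 14-acetate 15-OTBDPS C18 acid | CC(C)(C)[Si](OC[C@@H](OC(C)=O)[C@@](C)(O)CC[C@]1(C)C2=CCC[C@](C)(C(=O)O)[C@H]2CC[C@H]1C)(c1ccccc1)c1ccccc1
F12 | step 15 | (13S,14R)-13,15-diol 14-PMB ether methyl ester | OC[C@@H](OCc1ccc(OC)cc1)[C@@](C)(O)CC[C@]1(C)C2=CCC[C@](C)(C(=O)OC)[C@H]2CC[C@H]1C
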